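(Readings and results were computed on assumed constants, and the scatter is random.)

An hour in the larch run is not an hour in the cedar run, and I want the exchange rate before I trust any curve.

| setting | cedar | larch | dusk | midnight | dawn |
|---|---|---|---|---|---|
| substrate | 0.31 M | 0.70 M | 0.47 M | 0.47 M | 0.47 M |
| partner | 0.446 M | 0.446 M | 0.446 M | 0.446 M | 0.446 M |
| temperature | −5 °C | 12 °C |  | 0 °C | 25 °C |
| remark | run made earlier | run made earlier | at 25 °C until 12 h, from then on at 0 °C |  |  |
| time |  |  | 2.5 d | 2.5 d | 2.5 d |

cedar run (percent of the substrate charged)

| time / d | target / % |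
|---|---|
| 0.625 | 3.3 |
| 1.25 | 4.7 |
| 2.08 | 8.0 |
| 2.50 | 8.4 |

larch run (percent of the substrate charged)

| time / h | target / % |
|---|---|
| 8.00 | 6.3 |
| 15.0 | 9.0 |
| 30.0 | 12.2 |

(each reading ± 0.5 percentage points)

1. which flask leads in amount of target, in percent of the substrate charged ("all alike" within 1.5 percentage points) (dusk / midnight / dawn / all alike)
2. how much target is there at the end, in percent of the substrate charged: dusk
3. how much target is there at the end, in percent of the substrate charged: midnight
4. how much target is there at the end, in percent of the substrate charged: dawn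

Midnight looks nearly like cedar: the same partner charge and the same time, but 5.00 K warmer and with more substrate. I assume the percent of target follows c(partner) and the heat, not c(substrate), although cedar and larch differ in substrate too. Equal yield should then mean equal progress, so I compare the two runs at one yield. Cedar shows 8.0% at 2.08 d, and larch passes that yield, by interpolation, at

12.4 h.

The clock ratio, a shift factor, is the cedar time over the larch time at equal yield:

S = 4.02.

It is a reading, with the scatter of 0.5 percentage points in it. I spread its logarithm evenly over the degrees. One round gives midnight a clock 1.51 times cedar's, so on a straight line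

y = 12.7%.

But larch bends at that height, so I go round again. Midnight's time in larch hours is

22.5 h,

and the larch curve there gives

y = 10.6%.

I commit to this second figure. Dusk's warm stage alone is worth 34.8 h larch hours, more than midnight's whole time. Dawn's clock runs past every reading, so I read nothing for dawn.

The forecast says dusk leads, with dusk 15%, midnight 12% and dawn 11.7%; its midnight stands above my figure. Of dawn it says “so it reaches equilibrium”.

The flasks give dusk 18.4%, midnight 12.3% and dawn 13.1%, so dusk leads.

    partner ⇌ dormant form (K = 0.880, k = 1.50 × 10⁻⁴ s⁻¹, Ea = 100 kJ mol⁻¹, ΔH = −26.0 kJ mol⁻¹)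
    target → over-reaction product (k = 9.20 × 10⁻⁶ s⁻¹, Ea = 104 kJ mol⁻¹)
    substrate + target → side product (k = 7.30 × 10⁻⁶ M⁻¹ s⁻¹, Ea = 90.0 kJ mol⁻¹)
    substrate + partner ⇌ target + by-product (K = 2.90, k = 2.40 × 10⁻⁵ M⁻¹ s⁻¹, Ea = 65.0 kJ mol⁻¹, ΔH = −20.0 kJ mol⁻¹)
    (constants at 25 °C)

Through S, midnight's 22.5 h on the larch clock gave 10.6%, and the flask's 12.3% stands 1.7 points above that figure, so midnight does not confirm S. Dusk stands at 15.1% at 0.500 d, above larch's last 12.2%, as 34.8 h suggested. Midnight's bend is partly the falling partner: held at its level, midnight gives 18.2%, and ten times the time gives 26.1%. The order falls if a run puts dusk below dawn; dusk leads by 5.3 points, and a partner charge of 0.312 M moves dusk by 5 percentage points.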